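All runs are calculated for an exercise, noise included.

A ratio of two product readings looks like a constant of the chemistry, but it carries the amounts of both nucleophiles, and those fall as you watch. The gamma run is this very flask followed so far.

common to all: starting material 0.029 M; second nucleophile 0.0232 M

| flask | first nucleophile | protic impurity | remark | time |
|---|---|---|---|---|
| gamma | 0.058 M | 2.9 mM | the very flask that is asked about, followed so far |  |
| flask | 0.0580 M | 2.90 mM |  | 1.0 h |

gamma run (percent of the starting material charged)

| time / min | target / % | other capture product / % |
|---|---|---|
| 4.00 | 6.6 | 4.7 |
| 8.00 | 16.6 | 12.2 |
| 12.0 | 24.8 | 14.8 |
| 15.0 | 32.3 | 18.2 |
| 20.0 | 34.7 | 18.4 |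
| 25.0 | 38.5 | 22.6 |

(each reading ± 1 percentage point)



1. share of target in target plus other capture product at 1.0 min
2. share of target in target plus other capture product at 8.0 min
3. share of target in target plus other capture product at 1.0 h

What does the chemistry itself prefer? Suppose one shared intermediate is captured by each nucleophile at a rate proportional to that nucleophile's concentration. The readings at 25.0 min give target over other capture product as 1.70, and dividing by the charge ratio gives 0.681. But by then the gamma run had already spent nucleophile, so go round once more, counting as spent what the two product readings hold, with the amounts halfway through that spending: 0.0524 M of first and 0.0199 M of second nucleophile. This gives 0.647, a reading that carries the scatter of the two readings behind it, for the selectivity factor s: the intermediate's preference for first over second nucleophile at equal concentration.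

What share does s give at the start? At the charges, the product ratio is 1.62, a share of 61.8 %.

How far does it drift? With the amounts that the two product readings leave at 25.0 min, s puts the ratio of fresh product at 1.82, a share of 64.6 %, higher than at the start. The pooled share trails the fresh one, so you would expect the middle time slightly above 61.8 % and the latest time near 64.6 %.

The forecast gave 59.5 %, 60.5 % and 65.5 %, on the ground that “The second nucleophile (0.8 equiv) depletes proportionally faster, so the share should drift upward.” Its early share stands lower than this reckoning.

The flask gives 62.5 %, 62.9 % and 65.1 %.

    first nucleophile + intermediate → target (k = 0.0989 /M/s)
    intermediate → solvolysis product (k = 0.00197 /s)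
    starting material → intermediate (k = 0.00111 /s)
    first nucleophile + protic impurity → quenched reagent (k = 0.335 /M/s)
    second nucleophile → decomposed reagent (k = 8.06 × 10⁻⁵ /s)
    second nucleophile + intermediate → other capture product (k = 0.145 /M/s)

At 1.0 min this flask stands at 62.5 %, against 61.8 % from s at the charges, and at 0.169 h it uses intermediate 1.8 times as fast by the step to target as by the step to other capture product. In the neighbour flask charged with 0.058 M of second nucleophile, s at the charges gives a share of 39.3 %, and that flask stands at 40.0 % at 1.0 min.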